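Assumption: (+)-larixol, a catalogue natural product, counts as commercially available. Labdane numbering is used throughout (C18 = 4α-methyl, C19 = 4β-methyl, C20 = 10β-methyl), and the lactone carbinol carbon of the target is called C16.

**Retrosynthetic overview**
1. Target ⇒ C15–C16 bond by a catalytic asymmetric vinylogous Mukaiyama aldol of a 2-silyloxy-4-methylfuran with the silyl-protected (13E)-6α,18-dihydroxylabda-8(17),13-dien-15-al.
2. Enal ⇒ E-enoate ⇒ C13 methyl ketone (Horner–Wadsworth–Emmons, then reduction and allylic oxidation).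
3. 18-OH ⇒ 1,5-hydrogen transfer from the 6α-alkoxy radical to the peri 4α-methyl (Barton nitrite photolysis), which sets C4.
4. Methyl ketone ⇒ (+)-larixol by permanganate side-chain degradation.
5. No ring is formed in the route: the decalin (C5, C6, C9, C10) comes from larixol and the butenolide from 4-methylfuran-2(5H)-one.

**Route**

Step 1
Reactants: 1 (+)-larixol
Product: 2 6α-hydroxy-14,15-dinorlabd-8(17)-en-13-one
Conditions: KMnO4, BnEt3NCl, CH2Cl2, 0 °C→rt
Reagents that add atoms: none
Why: Permanganate oxidative degradation of the vinyl carbinol (dihydroxylation, then glycol/ketol cleavage) removes C14–C15 and leaves the C13 oxygen as the ketone, while the hindered 8(17)-methylene and the peri-shielded 6α-OH survive, as with manool and sclareol.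

Step 2
Reactants: 2 6α-hydroxy-14,15-dinorlabd-8(17)-en-13-one
Product: 3 ethyl (13E)-6α-hydroxylabda-8(17),13-dien-15-oate
Conditions: (EtO)2P(O)CH2CO2Et, NaH (excess), THF, 0 °C→reflux; chromatography (E isomer)
Reagents that add atoms: triethyl phosphonoacetate CCOC(=O)CP(=O)(OCC)OCC
Why: Horner–Wadsworth–Emmons olefination of the methyl ketone gives mainly the thermodynamically preferred E-trisubstituted enoate (about 5:1), and the free alcohol is carried as its alkoxide.

Step 3
Reactants: 3 ethyl (13E)-6α-hydroxylabda-8(17),13-dien-15-oate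
Product: 4 ethyl (13E)-6α-(nitrosooxy)labda-8(17),13-dien-15-oate
Conditions: NOCl, pyridine, −20 °C
Reagents that add atoms: nitrosyl chloride O=NCl
Why: O-Nitrosation of the secondary alcohol is fast and sterically undemanding, retains C6 configuration, and is much faster than NOCl addition to the hindered or electron-poor alkenes in pyridine.

Step 4
Reactants: 4 ethyl (13E)-6α-(nitrosooxy)labda-8(17),13-dien-15-oate
Product: 6 ethyl (13E)-6α-hydroxy-18-(hydroxyimino)labda-8(17),13-dien-15-oate, via ethyl (13E)-6α-hydroxy-18-nitrosolabda-8(17),13-dien-15-oate 5 (not isolated)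
Conditions: hν (Hg lamp, Pyrex), PhH, N2, 15 °C; then i-PrOH, reflux
Reagents that add atoms: none
Why: Barton nitrite photolysis: the equatorial 6α-alkoxy radical lies about 2.5 Å from the peri 4α-methyl (about 3.5 Å from the 4β-methyl), so 1,5-hydrogen transfer and NO recombination functionalise C18 selectively and set C4, and the nitroso compound tautomerises to the oxime.

Step 5
Reactants: 6 ethyl (13E)-6α-hydroxy-18-(hydroxyimino)labda-8(17),13-dien-15-oate
Product: 7 ethyl (13E)-6α-hydroxy-18-oxolabda-8(17),13-dien-15-oate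
Conditions: aq. TiCl3, NH4OAc, THF/H2O, rt
Reagents that add atoms: water O
Why: Buffered Ti(III) reductive deoximation (N–O cleavage, then imine hydrolysis) frees the non-epimerisable neopentyl aldehyde, which sits in equilibrium with its 6α,18-lactol, without touching the enoate or the alkenes.

Step 6
Reactants: 7 ethyl (13E)-6α-hydroxy-18-oxolabda-8(17),13-dien-15-oate
Product: 8 (13E)-labda-8(17),13-diene-6α,15,18-triol
Conditions: LiAlH4, THF, 0 °C
Reagents that add atoms: none
Why: Hydride reduction takes the aldehyde (or lactol) to the 18-alcohol and the β,β-disubstituted enoate to the allylic alcohol by 1,2-reduction, with alkene geometry retained.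

Step 7
Reactants: 8 (13E)-labda-8(17),13-diene-6α,15,18-triol
Product: 9 (13E)-6α,18-dihydroxylabda-8(17),13-dien-15-al
Conditions: MnO2, CH2Cl2, rt
Reagents that add atoms: none
Why: Activated MnO2 oxidises only the allylic primary alcohol, leaving the neopentyl primary and hindered secondary alcohols and the E geometry intact.

Step 8
Reactants: 9 (13E)-6α,18-dihydroxylabda-8(17),13-dien-15-al
Product: 10 (13E)-6α,18-bis(triethylsilyloxy)labda-8(17),13-dien-15-al
Conditions: TESOTf, 2,6-lutidine, CH2Cl2, −78→0 °C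
Reagents that add atoms: triethylsilyl triflate CC[Si](CC)(CC)OS(=O)(=O)C(F)(F)F
Why: The silyl triflate with a hindered base silylates both the primary and the peri-hindered secondary alcohol at low temperature without enolising the enal, masking the diol from the Lewis acid of the last step.

Step 9
Reactants: 11 4-methylfuran-2(5H)-one
Product: 12 trimethyl[(4-methylfuran-2-yl)oxy]silane
Conditions: TMSOTf, Et3N, Et2O, 0 °C; distil
Reagents that add atoms: trimethylsilyl triflate C[Si](C)(C)OS(=O)(=O)C(F)(F)F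
Why: Soft enolisation and O-silylation of the butenolide gives the aromatic 2-silyloxyfuran, a γ-nucleophilic dienolate equivalent.

Step 10
Reactants: 10 (13E)-6α,18-bis(triethylsilyloxy)labda-8(17),13-dien-15-al; 12 trimethyl[(4-methylfuran-2-yl)oxy]silane
Product: 14 (5S)-5-[(1S,2E)-1-hydroxy-5-[(1S,4S,4aR,5R,8aR)-4-hydroxy-5-(hydroxymethyl)-5,8a-dimethyl-2-methylidenedecahydronaphthalen-1-yl]-3-methylpent-2-en-1-yl]-4-methylfuran-2(5H)-one, via 15-O-trimethylsilyl-6,18-bis-O-triethylsilyl aldol adduct 13 (not isolated)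
Conditions: 12 (2.5 equiv), Ti(OiPr)4/(R)-BINOL (20 mol %), Et2O, −20 °C; then HF·pyridine, THF, 0 °C→rt
Reagents that add atoms: none
Why: Catalytic asymmetric vinylogous Mukaiyama aldol at the furan γ-carbon: the (R)-BINOL–Ti complex directs Re-face attack on the enal (15S, Keck-type sense) and the open transition state gives the threo adduct (16S); HF·pyridine then removes the three silyl groups without base, and the minor erythro isomer is separated by chromatography.

**Compound list**
1 | (+)-larixol, (13S)-labda-8(17),14-diene-6α,13-diol | C=C1C[C@H](O)[C@H]2C(C)(C)CCC[C@]2(C)[C@H]1CC[C@](C)(O)C=C | starting material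
2 | 6α-hydroxy-14,15-dinorlabd-8(17)-en-13-one | C=C1C[C@H](O)[C@H]2C(C)(C)CCC[C@]2(C)[C@H]1CCC(C)=O | intermediate
3 | ethyl (13E)-6α-hydroxylabda-8(17),13-dien-15-oate | C=C1C[C@H](O)[C@H]2C(C)(C)CCC[C@]2(C)[C@H]1CC/C(C)=C/C(=O)OCC | intermediate
4 | ethyl (13E)-6α-(nitrosooxy)labda-8(17),13-dien-15-oate (6α-nitrite ester) | C=C1C[C@H](ON=O)[C@H]2C(C)(C)CCC[C@]2(C)[C@H]1CC/C(C)=C/C(=O)OCC | intermediate
5 | ethyl (13E)-6α-hydroxy-18-nitrosolabda-8(17),13-dien-15-oate | C=C1C[C@H](O)[C@H]2[C@](C)(CN=O)CCC[C@]2(C)[C@H]1CC/C(C)=C/C(=O)OCC | intermediate (not isolated)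
6 | ethyl (13E)-6α-hydroxy-18-(hydroxyimino)labda-8(17),13-dien-15-oate | C=C1C[C@H](O)[C@H]2[C@](C)(/C=N/O)CCC[C@]2(C)[C@H]1CC/C(C)=C/C(=O)OCC | intermediate
7 | ethyl (13E)-6α-hydroxy-18-oxolabda-8(17),13-dien-15-oate (in equilibrium with its 6α,18-lactol) | C=C1C[C@H](O)[C@H]2[C@](C)(C=O)CCC[C@]2(C)[C@H]1CC/C(C)=C/C(=O)OCC | intermediate
8 | (13E)-labda-8(17),13-diene-6α,15,18-triol | C=C1C[C@H](O)[C@H]2[C@](C)(CO)CCC[C@]2(C)[C@H]1CC/C(C)=C/CO | intermediate
9 | (13E)-6α,18-dihydroxylabda-8(17),13-dien-15-al | C=C1C[C@H](O)[C@H]2[C@](C)(CO)CCC[C@]2(C)[C@H]1CC/C(C)=C/C=O | intermediate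
10 | (13E)-6α,18-bis(triethylsilyloxy)labda-8(17),13-dien-15-al | C=C1C[C@H](O[Si](CC)(CC)CC)[C@H]2[C@](C)(CO[Si](CC)(CC)CC)CCC[C@]2(C)[C@H]1CC/C(C)=C/C=O | intermediate
11 | 4-methylfuran-2(5H)-one | CC1=CC(=O)OC1 | starting material
12 | trimethyl[(4-methylfuran-2-yl)oxy]silane | Cc1coc(O[Si](C)(C)C)c1 | intermediate
13 | (15S,16S) aldol adduct, 15-O-trimethylsilyl-6,18-bis-O-triethylsilyl ether of 14 | C=C1C[C@H](O[Si](CC)(CC)CC)[C@H]2[C@](C)(CO[Si](CC)(CC)CC)CCC[C@]2(C)[C@H]1CC/C(C)=C/[C@H](O[Si](C)(C)C)[C@H]1OC(=O)C=C1C | intermediate (not isolated)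
14 | (5S)-5-[(1S,2E)-1-hydroxy-5-[(1S,4S,4aR,5R,8aR)-4-hydroxy-5-(hydroxymethyl)-5,8a-dimethyl-2-methylidenedecahydronaphthalen-1-yl]-3-methylpent-2-en-1-yl]-4-methylfuran-2(5H)-one | C=C1C[C@H](O)[C@H]2[C@](C)(CO)CCC[C@]2(C)[C@H]1CC/C(C)=C/[C@H](O)[C@H]1OC(=O)C=C1C | target

**Totals**
Total step count: 10. Longest linear sequence: 9 steps (steps 1–8 and 10, from 1 to 14).

**Steps most likely to fail**

Step 4 (nitrite photolysis). The 6α-alkoxy radical can also fragment across C6–C7 to an allylic radical, and NO trapping or oxime formation may be low-yielding. The fallback sets out from 3 and comes back at 8. Alcohol 3 is treated with excess PhI(OAc)2/I2 under irradiation in cyclohexane (hypoiodite relay with double functionalisation of the neopentyl C18) to give ethyl (13E)-18-acetoxy-6α,18-epoxylabda-8(17),13-dien-15-oate F1. LiAlH4 then reduces the lactol acetate and the ester of F1 together to triol 8.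

Step 10 (asymmetric vinylogous aldol). Facial and threo/erythro control with a 4-methyl-substituted silyloxyfuran on this enal is unproven. The fallback sets out from 10 and comes back at 14. BF3·OEt2-mediated addition of 12 to 10 (threo-selective, no facial control) gives, after aqueous work-up, the two threo alcohols: the (15S,16S) bis-triethylsilyl ether F2 and its (15R,16R) diastereomer F3. A Sharpless kinetic resolution (Ti(OiPr)4, L-(+)-DIPT, t-BuOOH, −20 °C) epoxidises only F3 to the erythro 13,14-epoxy alcohol F4. The untouched F2 is separated and desilylated with HF·pyridine to 14.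

Step 2 (olefination). The E/Z ratio is only moderate and the isomers may be hard to separate. The fallback sets out from 2 and comes back at 3. Ketone 2 is converted with LDA and ClP(O)(OEt)2 into the kinetic enol diethyl phosphate F5, which LDA eliminates to the terminal alkyne (6α)-14,15-dinorlabd-8(17)-en-13(16)-yn-6-ol F6. Zirconium-catalysed syn-carboalumination (Me3Al, Cp2ZrCl2, CH2Cl2) gives the (E)-alkenylalane F7, which is trapped in the flask with ethyl chloroformate to give 3 as the single E isomer.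

**Further compounds**
F1 | step 4 | ethyl (13E)-18-acetoxy-6α,18-epoxylabda-8(17),13-dien-15-oate (lactol acetate, C18 epimers) | C=C1C[C@@H]2OC(OC(C)=O)[C@]3(C)CCC[C@](C)([C@H]1CC/C(C)=C/C(=O)OCC)[C@@H]23
F2 | step 10 | (15S,16S) aldol adduct, 6,18-bis-O-triethylsilyl ether of 14 with free 15-OH | C=C1C[C@H](O[Si](CC)(CC)CC)[C@H]2[C@](C)(CO[Si](CC)(CC)CC)CCC[C@]2(C)[C@H]1CC/C(C)=C/[C@H](O)[C@H]1OC(=O)C=C1C
F3 | step 10 | (15R,16R) diastereomer of F2 | C=C1C[C@H](O[Si](CC)(CC)CC)[C@H]2[C@](C)(CO[Si](CC)(CC)CC)CCC[C@]2(C)[C@H]1CC/C(C)=C/[C@@H](O)[C@@H]1OC(=O)C=C1C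
F4 | step 10 | erythro 13,14-epoxy alcohol formed from F3 | C=C1C[C@H](O[Si](CC)(CC)CC)[C@H]2[C@](C)(CO[Si](CC)(CC)CC)CCC[C@]2(C)[C@H]1CC[C@]3(C)O[C@H]3[C@@H](O)[C@@H]1OC(=O)C=C1C
F5 | step 2 | diethyl 6α-hydroxy-14,15-dinorlabda-8(17),13(16)-dien-13-yl phosphate (enol phosphate) | C=C1C[C@H](O)[C@H]2C(C)(C)CCC[C@]2(C)[C@H]1CCC(=C)OP(=O)(OCC)OCC
F6 | step 2 | (6α)-14,15-dinorlabd-8(17)-en-13(16)-yn-6-ol (terminal alkyne) | C=C1C[C@H](O)[C@H]2C(C)(C)CCC[C@]2(C)[C@H]1CCC#C
F7 | step 2 | (E)-alkenyl dimethylalane from carboalumination of F6, as its 6-O-dimethylaluminium alkoxide | C=C1C[C@H](O[Al](C)C)[C@H]2C(C)(C)CCC[C@]2(C)[C@H]1CC/C(C)=C/[Al](C)C
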